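**Retrosynthetic overview**

1. Feature: the benzo ring (C4a, C5, C6, C7, C8, C8a) of the 2H-chromene is a hydroquinone mono-ether. Ether oxygen O1 sits on C8a, para to the free hydroxyl on C6, with the C8 methyl ortho to O1. This is the oxygen pattern a chromium alkoxycarbene leaves after benzannulation (carbene carbon = C8a, inserted CO = C6).
2. Key disconnection C8a–C4a, C5–C6, C6–C7: chromenol ⇒ pentacarbonylchromium alkoxy(isopropenyl)carbene whose alkoxy group is the (S,Z)-enynyl tertiary carbinol. The pyran ring closes first (alkyne insertion), the benzene ring second (CO insertion, 6π-electrocyclisation).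
3. Carbene complex ⇒ tertiary (Z)-enynol + pivaloyloxy(isopropenyl)carbene (from 2-bromopropene and Cr(CO)6), generated and consumed in one flask.
4. Enynol ⇒ (Z)-iodoalkenyl carbinol + trimethylsilylacetylene (Sonogashira); iodoalkene ⇒ (S)-propargylic alcohol (iodination, diimide).
5. (S)-Propargylic alcohol ⇒ geranylgeraniol: Sharpless epoxidation sets the only stereocentre (future C2), and epoxy chloride fragmentation unveils the alkyne.

Key step: step 9

Remark: chromene numbering (O1, C2, C3, C4, C4a, C5–C8, C8a) is used for these atoms in all intermediates. Because 2,2-disubstituted 2H-chromenes open reversibly at O1–C2 under UV light, which would racemise C2, the last step is run in amber glass and chromium is released with visible light only.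

**Route**

Step 1
Reactants: 1 (2E,6E,10E)-geranylgeraniol
Product: 2 (2S,3S)-2,3-epoxygeranylgeraniol {[(2S,3S)-3-methyl-3-[(3E,7E)-4,8,12-trimethyltrideca-3,7,11-trien-1-yl]oxiran-2-yl]methanol}
Conditions: Ti(OiPr)4 (10 mol%), L-(+)-diethyl tartrate (12 mol%), t-BuOOH (2 equiv), 4 Å MS, CH2Cl2, −20 °C
Reagents that add atoms: tert-butyl hydroperoxide, CC(C)(C)OO
Why: Sharpless asymmetric epoxidation; the titanium tartrate binds the allylic alcohol so only the C2=C3 alkene is oxidised, and L-(+)-tartrate delivers oxygen to the face that gives the (2S,3S) epoxide of an E-geraniol-type alcohol, which sets the centre that becomes C2 of the chromene.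

Step 2
Reactants: 2 (2S,3S)-2,3-epoxygeranylgeraniol
Product: 3 (2S,3R)-3-(chloromethyl)-2-methyl-2-[(3E,7E)-4,8,12-trimethyltrideca-3,7,11-trien-1-yl]oxirane (2,3-epoxygeranylgeranyl chloride)
Conditions: PPh3 (1.3 equiv), CCl4, NaHCO3, reflux
Reagents that add atoms: carbon tetrachloride, ClC(Cl)(Cl)Cl
Why: Appel chlorination by SN2 at the primary carbinol; the buffered neutral medium leaves the epoxide and both stereocentres untouched (the descriptor of the CH carbon changes only through the CIP priority of CH2Cl).

Step 3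
Reactants: 3 2,3-epoxygeranylgeranyl chloride
Product: 4 (3S,6E,10E)-3,7,11,15-tetramethylhexadeca-6,10,14-trien-1-yn-3-ol
Conditions: n-BuLi (3.3 equiv), THF, −40 → −20 °C; then H2O
Reagents that add atoms: none
Why: Base-induced fragmentation of a 2,3-epoxy chloride (lithiation at C1, β-elimination opening the C2–O bond, dehydrochlorination of the chlorovinyl alkoxide to the alkynide); the C3–O bond is never broken, so the tertiary carbinol keeps its configuration (S).

Step 4
Reactants: 4 (S)-propargylic alcohol
Product: 5 (3S,6E,10E)-1-iodo-3,7,11,15-tetramethylhexadeca-6,10,14-trien-1-yn-3-ol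
Conditions: n-BuLi (2.05 equiv), THF, −78 °C; I2 (1.0 equiv), −78 °C; aq. Na2S2O3
Reagents that add atoms: iodine, II
Why: Electrophilic iodination of the lithium acetylide with one equivalent of iodine at −78 °C, which should outpace any reaction of iodine with the alkoxide or the trisubstituted alkenes.

Step 5
Reactants: 5 iodoalkyne
Product: 6 (1Z,3S,6E,10E)-1-iodo-3,7,11,15-tetramethylhexadeca-1,6,10,14-tetraen-3-ol
Conditions: 2-nitrobenzenesulfonylhydrazide (3 equiv), Et3N, THF/i-PrOH (1:1), rt
Reagents that add atoms: none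
Why: Diimide reduction; concerted syn transfer of two hydrogens to the iodoalkyne gives the (Z)-iodoalkene, while trisubstituted alkenes are reduced far more slowly by diimide.

Step 6
Reactants: 6 (Z)-iodoalkenyl carbinol; 7 trimethylsilylacetylene (1.5 equiv)
Product: 8 (3Z,5S,8E,12E)-5,9,13,17-tetramethyl-1-(trimethylsilyl)octadeca-3,8,12,16-tetraen-1-yn-5-ol
Conditions: Pd(PPh3)4 (5 mol%), CuI (10 mol%), Et3N, THF, rt
Reagents that add atoms: none
Why: Sonogashira coupling of the alkenyl iodide with retention of the Z geometry; the free tertiary alcohol is tolerated.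

Step 7
Reactants: 8 silylated enynol
Product: 9 (3Z,5S,8E,12E)-5,9,13,17-tetramethyloctadeca-3,8,12,16-tetraen-1-yn-5-ol
Conditions: K2CO3 (0.3 equiv), MeOH, 0 °C
Reagents that add atoms: none
Why: Base-catalysed methanolysis of the alkynyl C–Si bond, mild enough to leave the Z-enynol intact at 0 °C.

Step 8
Reactants: 10 2-bromopropene; 11 chromium hexacarbonyl
Product: 14 tetramethylammonium pentacarbonyl(2-methyl-1-oxidoprop-2-en-1-ylidene)chromate, via isopropenyllithium 12 (not isolated), via lithium acylchromate 13 (not isolated)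
Conditions: t-BuLi (2.0 equiv), Et2O, −78 °C; Cr(CO)6, −78 °C → rt; then Me4NBr, H2O, 0 °C
Reagents that add atoms: tetramethylammonium bromide, C[N+](C)(C)C.[Br-]
Why: Fischer carbene route; bromine–lithium exchange gives isopropenyllithium, which adds to a CO ligand of Cr(CO)6, and the acyl chromate is isolated as its storable tetramethylammonium salt by cation metathesis.

Step 9
Reactants: 9 (S,Z)-enynol; 14 tetramethylammonium acylchromate (1.3 equiv)
Product: 18 (2S)-2,8-dimethyl-2-[(3E,7E)-4,8,12-trimethyltrideca-3,7,11-trien-1-yl]-2H-chromen-6-ol (the target), via pivaloyloxycarbene complex 15 (not isolated), via enynyloxycarbene complex 16 (not isolated), via tricarbonylchromium arene complex 17 (not isolated)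
Conditions: 14, PivCl (1.25 equiv), CH2Cl2, −40 °C; then 9, 2,6-di-tert-butylpyridine, −40 → 0 °C; cold filtration (Celite), solvent switch to degassed toluene (5 mM), 50–55 °C, Ar, dark; then air, visible light (λ > 420 nm), Et2O, rt
Reagents that add atoms: none
Why: Proposed new method: neither the alcoholysis of an acyloxycarbene complex by a tertiary alcohol nor a Dötz benzannulation through a tertiary, Z-enyne-bearing alkoxy tether has been shown; the first is the known exchange for primary and hindered secondary alcohols and should still run because the carbene carbon of 15 is a far stronger electrophile than an acyl chloride, pivalate shields the acyl carbon, and only the O–H bond of 9 is engaged. On warming, 16 loses a cis CO, the tethered alkyne coordinates and inserts into Cr=C8a with its inner carbon (C4a–C8a), CO then inserts at the former alkyne terminus (C5–C6) to give a chromium-bound dienylketene, and 6π-electrocyclisation onto the isopropenyl CH2 (C6–C7) followed by tautomerisation gives the phenol as its Cr(CO)3 complex 17, which air and visible light release. The closest known reaction type is the intramolecular Dötz benzannulation of aryl- and alkenylcarbene complexes whose alkyne is tethered through the carbene oxygen by a saturated primary alkoxy chain. The pyran ring closes first, in the insertion event, as a 6-exo-dig closure across the O1–C2–C3=C4 tether, and the benzene ring closes second by the 6π-electrocyclisation of the ketene. No stereocentre is formed; C2 keeps its S configuration because none of its four bonds is broken, provided that ionisation of the tertiary allylic C–O bond of 16 (non-polar medium, hindered base, ≤ 55 °C) and photochemical O1–C2 opening of the chromene (no light below 420 nm) are kept out. The step needs regioselective alkyne insertion, secured by the four-atom Z-alkene tether that can only deliver the inner alkyne carbon to C8a, phenol formation over CO-free cyclopentannulation, favoured for alkenylcarbenes of chromium, and intramolecular over intermolecular alkyne capture, secured by 5 mM dilution.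

**Compound list**

1 | (2E,6E,10E)-geranylgeraniol | CC(C)=CCC/C(C)=C/CC/C(C)=C/CC/C(C)=C/CO | starting material
2 | (2S,3S)-2,3-epoxygeranylgeraniol | CC(C)=CCC/C(C)=C/CC/C(C)=C/CC[C@]1(C)O[C@H]1CO | intermediate
3 | (2S,3R)-3-(chloromethyl)-2-methyl-2-[(3E,7E)-4,8,12-trimethyltrideca-3,7,11-trien-1-yl]oxirane | CC(C)=CCC/C(C)=C/CC/C(C)=C/CC[C@]1(C)O[C@H]1CCl | intermediate
4 | (3S,6E,10E)-3,7,11,15-tetramethylhexadeca-6,10,14-trien-1-yn-3-ol | CC(C)=CCC/C(C)=C/CC/C(C)=C/CC[C@@](C)(C#C)O | intermediate
5 | (3S,6E,10E)-1-iodo-3,7,11,15-tetramethylhexadeca-6,10,14-trien-1-yn-3-ol | CC(C)=CCC/C(C)=C/CC/C(C)=C/CC[C@@](C)(C#CI)O | intermediate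
6 | (1Z,3S,6E,10E)-1-iodo-3,7,11,15-tetramethylhexadeca-1,6,10,14-tetraen-3-ol | CC(C)=CCC/C(C)=C/CC/C(C)=C/CC[C@@](C)(/C=C\I)O | intermediate
7 | trimethylsilylacetylene | C#C[Si](C)(C)C | starting material
8 | (3Z,5S,8E,12E)-5,9,13,17-tetramethyl-1-(trimethylsilyl)octadeca-3,8,12,16-tetraen-1-yn-5-ol | CC(C)=CCC/C(C)=C/CC/C(C)=C/CC[C@@](C)(/C=C\C#C[Si](C)(C)C)O | intermediate
9 | (3Z,5S,8E,12E)-5,9,13,17-tetramethyloctadeca-3,8,12,16-tetraen-1-yn-5-ol | CC(C)=CCC/C(C)=C/CC/C(C)=C/CC[C@@](C)(/C=C\C#C)O | intermediate
10 | 2-bromopropene | CC(Br)=C | starting material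
11 | chromium hexacarbonyl | O=C=[Cr](=C=O)(=C=O)(=C=O)(=C=O)=C=O | starting material
12 | isopropenyllithium | [Li]C(C)=C | intermediate
13 | lithium pentacarbonyl(2-methyl-1-oxidoprop-2-en-1-ylidene)chromate | C=C(C)C([O-])=[Cr](=C=O)(=C=O)(=C=O)(=C=O)=C=O.[Li+] | intermediate
14 | tetramethylammonium pentacarbonyl(2-methyl-1-oxidoprop-2-en-1-ylidene)chromate | C=C(C)C([O-])=[Cr](=C=O)(=C=O)(=C=O)(=C=O)=C=O.C[N+](C)(C)C | intermediate
15 | pentacarbonyl[(pivaloyloxy)(prop-1-en-2-yl)methylidene]chromium | C=C(C)C(OC(=O)C(C)(C)C)=[Cr](=C=O)(=C=O)(=C=O)(=C=O)=C=O | intermediate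
16 | pentacarbonyl[(prop-1-en-2-yl){[(3Z,5S,8E,12E)-5,9,13,17-tetramethyloctadeca-3,8,12,16-tetraen-1-yn-5-yl]oxy}methylidene]chromium | CC(C)=CCC/C(C)=C/CC/C(C)=C/CC[C@@](C)(/C=C\C#C)OC(C(C)=C)=[Cr](=C=O)(=C=O)(=C=O)(=C=O)=C=O | intermediate
17 | tricarbonyl{η6-(2S)-2,8-dimethyl-2-[(3E,7E)-4,8,12-trimethyltrideca-3,7,11-trien-1-yl]-2H-chromen-6-ol}chromium, Cr on the benzo ring (η6 bond written as two components) | CC(C)=CCC/C(C)=C/CC/C(C)=C/CC[C@@]1(C)C=Cc2cc(O)cc(C)c2O1.O=C=[Cr](=C=O)=C=O | intermediate
18 | (2S)-2,8-dimethyl-2-[(3E,7E)-4,8,12-trimethyltrideca-3,7,11-trien-1-yl]-2H-chromen-6-ol | CC(C)=CCC/C(C)=C/CC/C(C)=C/CC[C@@]1(C)C=Cc2cc(O)cc(C)c2O1 | target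

**Step count**

Total: 9 steps. Longest linear sequence: 8 steps (steps 1–7 and 9) from geranylgeraniol; step 8 is a one-step branch.

**Steps most likely to fail**

1. Step 9 (proposed new method). Four processes threaten it:
 - thermal decomposition of the pivaloyloxycarbene before the hindered tertiary alcohol has added;
 - ionisation of the tertiary allylic C–O bond of the alkoxycarbene (the acyl chromate is a good leaving group), leading to elimination or loss of configuration;
 - electrocyclic opening of the transient, non-aromatic 2H-pyran at the vinylcarbene/vinylketene stage, which would also erode configuration at C2;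
 - intermolecular alkyne insertion (oligomerisation).

 Fallback, known chemistry throughout, sets out from 4 and comes back at 18. The arene is brought in ready-made and the pyran is closed by a C–O coupling in which the tertiary C–O bond of 4 is again a spectator. 4-Amino-3-methylphenol is O-silylated (TIPSCl, imidazole, DMF) to 2-methyl-4-[(triisopropylsilyl)oxy]aniline F1. Iodination ortho to nitrogen (ICl, NaHCO3, CH2Cl2/MeOH, 0 °C) should give 2-iodo-6-methyl-4-[(triisopropylsilyl)oxy]aniline F2. Sandmeyer bromination (t-BuONO, CuBr2, MeCN) converts it into (4-bromo-3-iodo-5-methylphenoxy)triisopropylsilane F3. Iodide-selective Sonogashira coupling of 4 with F3 (Pd(PPh3)2Cl2, CuI, Et3N, THF, rt) should give (3S,6E,10E)-1-{2-bromo-3-methyl-5-[(triisopropylsilyl)oxy]phenyl}-3,7,11,15-tetramethylhexadeca-6,10,14-trien-1-yn-3-ol F4. Lindlar semi-hydrogenation (H2, Pd/CaCO3/Pb, quinoline, EtOAc) should give (1Z,3S,6E,10E)-1-{2-bromo-3-methyl-5-[(triisopropylsilyl)oxy]phenyl}-3,7,11,15-tetramethylhexadeca-1,6,10,14-tetraen-3-ol F5. Intramolecular Buchwald–Hartwig etherification of the tertiary alcohol (Pd(OAc)2, 2-(di-tert-butylphosphino)-1,1′-binaphthyl, Cs2CO3, toluene, 80 °C) should give triisopropyl{[(2S)-2,8-dimethyl-2-[(3E,7E)-4,8,12-trimethyltrideca-3,7,11-trien-1-yl]-2H-chromen-6-yl]oxy}silane F6. Desilylation (TBAF, THF, 0 °C) then gives 18.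

2. Step 5. Over-reduction of the iodoalkene to the saturated iodide, slow competing reduction of chain alkenes, or reductive loss of iodine may occur under prolonged exposure to diimide.

 Fallback sets out from 5 and comes back at 6. Hydrogen transfer is replaced by hydroboration–protodeboronation. syn-Hydroboration of the iodoalkyne with dicyclohexylborane (2.2 equiv, THF, 0 °C; the first equivalent is taken up by the hydroxyl group) should give dicyclohexyl{(1Z,3S,6E,10E)-3-[(dicyclohexylboranyl)oxy]-1-iodo-3,7,11,15-tetramethylhexadeca-1,6,10,14-tetraen-1-yl}borane F7. Its alkenyl C–B bond is cleaved with retention by acetic acid, and aqueous work-up gives 6.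

3. Step 7. The free (Z)-enynol is the most fragile intermediate of the sequence. In basic methanol it may be consumed by 5-exo-dig addition of the alkoxide to the alkyne or by oligomerisation of the terminal enyne, both promoted by copper or palladium carried over from step 6.

 Fallback sets out from 6 and comes back at 9, skipping 8. Negishi coupling of 6 with ethynylzinc bromide (from ethynylmagnesium bromide and ZnBr2, 3 equiv, Pd(PPh3)4, THF, 0 °C → rt) installs the unprotected ethynyl group directly under non-protic conditions. No new compound is made.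

**Further compounds**

F1 | step 9 | 2-methyl-4-[(triisopropylsilyl)oxy]aniline | Cc1cc(O[Si](C(C)C)(C(C)C)C(C)C)ccc1N
F2 | step 9 | 2-iodo-6-methyl-4-[(triisopropylsilyl)oxy]aniline | Cc1cc(O[Si](C(C)C)(C(C)C)C(C)C)cc(I)c1N
F3 | step 9 | (4-bromo-3-iodo-5-methylphenoxy)triisopropylsilane | Cc1cc(O[Si](C(C)C)(C(C)C)C(C)C)cc(I)c1Br
F4 | step 9 | (3S,6E,10E)-1-{2-bromo-3-methyl-5-[(triisopropylsilyl)oxy]phenyl}-3,7,11,15-tetramethylhexadeca-6,10,14-trien-1-yn-3-ol | CC(C)=CCC/C(C)=C/CC/C(C)=C/CC[C@@](C)(C#Cc1cc(O[Si](C(C)C)(C(C)C)C(C)C)cc(C)c1Br)O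
F5 | step 9 | (1Z,3S,6E,10E)-1-{2-bromo-3-methyl-5-[(triisopropylsilyl)oxy]phenyl}-3,7,11,15-tetramethylhexadeca-1,6,10,14-tetraen-3-ol | CC(C)=CCC/C(C)=C/CC/C(C)=C/CC[C@@](C)(/C=C\c1cc(O[Si](C(C)C)(C(C)C)C(C)C)cc(C)c1Br)O
F6 | step 9 | triisopropyl{[(2S)-2,8-dimethyl-2-[(3E,7E)-4,8,12-trimethyltrideca-3,7,11-trien-1-yl]-2H-chromen-6-yl]oxy}silane | CC(C)=CCC/C(C)=C/CC/C(C)=C/CC[C@@]1(C)C=Cc2cc(O[Si](C(C)C)(C(C)C)C(C)C)cc(C)c2O1
F7 | step 5 | dicyclohexyl{(1Z,3S,6E,10E)-3-[(dicyclohexylboranyl)oxy]-1-iodo-3,7,11,15-tetramethylhexadeca-1,6,10,14-tetraen-1-yl}borane | CC(C)=CCC/C(C)=C/CC/C(C)=C/CC[C@@](C)(/C=C(\I)B(C1CCCCC1)C1CCCCC1)OB(C1CCCCC1)C1CCCCC1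
F0 | step 7 | none | none
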